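The runs were computed with made-up constants; the scatter is artificial.

Substrate left over beside a short charge of partner is where I start on the quick number you asked for, with your hunch in mind that more substrate saves more single product.

| flask | substrate | partner | remark | time |
|---|---|---|---|---|
| north-east | 0.025 M | 0.083 M | run made earlier |  |
| beta | 0.025 M | 0.0550 M |  | 10 min |
| gamma | 0.050 M | 0.0550 M |  | 10 min |
| alpha | 0.10 M | 0.0550 M |  | 10 min |
| zeta | 0.20 M | 0.0550 M |  | 10 min |

north-east run (percent of the substrate charged): time / s: single product / % = 20.0: 15.8; 40.0: 16.8; 60.0: 14.4; 80.0: 13.0; 90.0: 11.7; 120: 9.2

(standard deviation of a reading: 0.5 percentage points)

- the analysis behind the earlier runs scatters by 0.5 percentage points, standard deviation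
- steps thought possible: substrate + partner -> single product + released group; partner + single product -> bis adduct + released group; substrate <-> dormant form
- "hardly changes" means that all values lie within two and a half points (for a concentration: within two and a half percent of the largest)

- amount of single product at the end, in percent of the substrate charged for beta, gamma, alpha, zeta, in this order
- the shape of the row from first to last (falls, then rises / hardly changes / rises, then falls / rises all the way / falls all the way)

Each step takes one partner, so I expect [partner] to cancel from the ratio of their rates. If the dormant form returns quickly, which the north-east run cannot prove, substrate and dormant form count as one pool, and single product in these flasks follows one curve against partner spent per substrate charged. A selectivity factor s, second step over first, puts the top of that curve at s^(−s/(s−1)) of the charge, which is 19.2% for s = 3 and 15.7% for s = 4. I take the north-east reading of 16.8% at 40.0 s, with its scatter of 0.5 percentage points, as that top; it lies between them, and interpolating in powers of ten gives a reading of s = 3.68. At that top the pool holds s times the single product and the rest is bis adduct, which took two partners each, so I get the crest ratio, the partner spent per substrate charged when single product stands highest, as 0.596.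

The charges give partner per substrate of 2.20 for beta, 1.10 for gamma, 0.550 for alpha and 0.275 for zeta. Beta holds enough to carry its substrate on to bis adduct, while in gamma, alpha and zeta the partner is the limiting reagent, and 10 min is long against the 40.0 s at which the north-east reading stands at 16.8%. Alpha stands nearest the crest ratio, so I commit to a row that rises, then falls, with alpha near the reading of 16.8%. The forecast reads 1.1%, 1.4%, 2.2%, 4.2%, a row that rises all the way, on the ground that “At higher substrate the burst eats the partner, so the second step starves and more single product survives”; my alpha stands higher than its 2.2%, and my row turns.

The flask gives 3.77%, 13.2%, 16.7% and 14.0%, a row that rises, then falls.

    substrate + partner → single product + released group (k = 0.254 /M/s)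
    partner + single product → bis adduct + released group (k = 0.650 /M/s)
    substrate ⇌ dormant form (K = 0.444, k = 0.0300 /s)

The row turns at 0.094 M of substrate, and the crest ratio puts that turn at the partner charge over 0.596, which is 0.0922 M. Zeta, at 0.275, sits at half the crest ratio, on the rising side of the curve, and holds 14.0% single product beside 6.76% bis adduct.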